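A one-step world has substrate become single ring and stop there; here the ring goes on reacting, so ask first how much of it gets out.

    substrate → single ring (k1 = 0.019 h⁻¹)
    2 substrate → open dimer (k2 = 0.056 L mol⁻¹ h⁻¹)
    substrate + open dimer → open trimer (k3 = 0.082 L mol⁻¹ h⁻¹)
    open dimer → ring dimer (k4 = 0.023 h⁻¹)
    substrate ⇌ dormant form (K5 = 0.67, k5 = 0.50 h⁻¹)
    single ring → over-reaction product (k6 = 0.0076 h⁻¹)

- eta: substrate 0.30 M; one stirred flow tank at steady state, fed with the mixture as stated, mean residence time 15 d
- epsilon: substrate 0.30 M; time 15 d; everything together in a closed stirred flask, run for 15 d

- percentages count the substrate that a species holds: one open dimer or ring dimer counts as two
- percentages count the substrate that a species holds: one open trimer counts as three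
- two of one species on the left: rate k times its square, two consumed each time
- the stated concentrations are those of everything mixed, before any reaction; amounts are the same in each set-up
- run time (epsilon): 15 d

1. the set-up with the highest amount of single ring at the outlet or at the end, in percent of the substrate put in ("none" if the first two lie within 2 percentage points) (eta / epsilon / none)
2. amount of single ring at the outlet or at the end, in percent of the substrate put in, eta
3. amount of single ring at the outlet or at the end, in percent of the substrate put in, epsilon

Follow one ring through the tank. It has two exits: outflow, at one over the residence time, and over-reaction at 0.0076 h⁻¹, the wider exit. The outlet therefore takes 26.8% of the ring made.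

Now reckon by age instead. Ages in a stirred tank spread exponentially about 15 d, and a ring of age t is intact with probability e^(−kt). Averaging over ages gives one over one plus k times the residence time, that product being a Damköhler number. The result is 26.8%, the survival share, the fraction of ring made that reaches the outlet unspent. The two routes are one formula written twice, resting on the same well-mixed tank, so their agreement tests nothing and the figure still has to meet a run.

Next reckon what the tank makes. Exchange with dormant form runs far faster than the flow, so c(dormant form) stays at 0.67 times c(substrate). Balance the feed against free substrate, dormant form and what the ring and open-dimer steps remove in one residence time, and set the trimer step aside. The quadratic gives c(substrate) = 0.0308 M in the tank. So 70.1% of the feed becomes ring, and the survival share leaves 18.8%.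

The closed flask has no outflow. Ring formed at the start faces the full 15 d and keeps 6.48%; ring formed at the last moment loses none. How far above that floor the flask lands depends on when ring forms, and my hand reckoning stops here, with no figure for the closed flask.

The forecast picks eta, the tank, with 18.7% there (18% to 19.4%) and 8.6% in the closed flask (8% to 9.2%), where “much of it has over-reacted”. My tank figure stands slightly above its value.

The simulation gives 18.7% for the tank and 8.48% for the closed flask, so eta stands. Strike the back reaction of dormant form to substrate and the tank's lead shrinks to 0.74 percentage points, inside the 2 points margin, a part of the story that turns the answer to none. Over-reaction is the main loss: struck from the tank, it leaves 69.8% of ring, and the survival share turns that into 18.7%. The same strike on the closed flask gives 65.2%, so its survival share reads 13.0%, below the tank's and above the floor of 6.48%.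

(The rate constants were drawn at random within sensible limits; what happens was integrated by code.)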